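Ring A (C4a, C5, C6, C7, C7a) with its C7 methyl carbinol is treated as a protected 4-hydroxy-4-methylcyclopent-2-enone, and the pyran carbons C1 (on C7a) and C4–C3 with the C3 methyl (on C4a) as a masked 1,5-keto aldehyde. The key step attaches both pyran arms to the linalool-derived (R)-silyloxy enone in one flask: vinylcopper addition at the β-carbon makes C7a–C1, and methallylation of the resulting enolate makes C4a–C4. Later C6 takes the side chain by aldol condensation, C5 its ester through an enol triflate, and ozonolysis of both arms with acid cyclodehydration across the C4a=C5 alkylidene closes the 4H-pyran.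

Key step: step 4

Remarks on the chemistry:
- Ring atoms carry cyclopenta[c]pyran numbers (C1, O2, C3, C4, C4a, C5, C6, C7, C7a); side-chain carbons are primed from the alkylidene carbon C1′.
- The target is read as the (6Z,7R) ester with a (3′S) side chain. C3 of (R)-linalool maps onto C7 with the same spatial arrangement, so the chiral pool supplies the correct enantiomer.
- The C7 oxygen stays a triethylsilyl ether to the last step: a tertiary triethylsilyl ether should survive every step and still leave with buffered HF.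
- Me3SiCl is left out of the key step, because it would cap the enolate as a silyl enol ether, which an allylic iodide does not alkylate.
- C2′ is carried as a mixture of epimers (17 to 25) because it ends as the ketone.
- The C6=C1′ bond is drawn with the chain on the C7 side throughout. This is assumed to be the preferred geometry; it can equilibrate once the push–pull chromophore exists.

Step 1
Reactants: 1 (R)-(−)-linalool
Product: 3 triethyl{[(1R)-1-methylcyclopent-2-en-1-yl]oxy}silane, via (1R)-1-methylcyclopent-2-en-1-ol 2 (not isolated)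
Conditions: second-generation Grubbs catalyst (0.5 mol %), CH2Cl2, 40 °C; then 2,6-lutidine, Et3SiOTf, 0 °C
Reagents that add atoms: triethylsilyl trifluoromethanesulfonate, CC[Si](CC)(CC)OS(=O)(=O)C(F)(F)F
Why: Ring-closing metathesis between the vinyl group and the trisubstituted alkene expels volatile 2-methylpropene without touching the carbinol centre, and silylation of the tertiary allylic alcohol by the silyl triflate in the same flask avoids isolating the volatile, water-soluble alcohol 2.

Step 2
Reactants: 3 triethyl{[(1R)-1-methylcyclopent-2-en-1-yl]oxy}silane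
Product: 4 (4R)-4-methyl-4-[(triethylsilyl)oxy]cyclopent-2-en-1-one
Conditions: CrO3, 3,5-dimethylpyrazole, CH2Cl2, −20 °C
Reagents that add atoms: chromium trioxide, O=[Cr](=O)=O
Why: Allylic oxidation of the only allylic CH2 by the CrO3–3,5-dimethylpyrazole complex (hexavalent chromium) should give the enone, the silyl ether blocking the oxidative 1,3-transposition that a free tertiary allylic alcohol would undergo.

Step 3
Reactants: 5 3-chloro-2-methylprop-1-ene
Product: 6 3-iodo-2-methylprop-1-ene
Conditions: NaI, acetone, rt, dark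
Reagents that add atoms: sodium iodide, [Na+].[I-]
Why: Finkelstein halide exchange driven by precipitation of NaCl; the light-sensitive allylic iodide is used freshly made.

Step 4
Reactants: 4 (4R)-4-methyl-4-[(triethylsilyl)oxy]cyclopent-2-en-1-one; 7 vinylmagnesium bromide; 6 3-iodo-2-methylprop-1-ene
Product: 10 (2R,3R,4R)-3-ethenyl-4-methyl-2-(2-methylprop-2-en-1-yl)-4-[(triethylsilyl)oxy]cyclopentan-1-one, via bromomagnesium enolate 8 (not isolated), via triphenylstannyl enolate 9 (not isolated)
Conditions: CuBr·SMe2 (10 mol %), THF, −78 °C, slow addition of 7; then Ph3SnCl, HMPA, −78 °C; then 6, −78 → −30 °C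
Reagents that add atoms: none
Why: A vinylcopper species formed from 7 and catalytic CuBr·SMe2 (monovalent copper) adds 1,4 to enone 4 at the β-carbon (future C7a), giving the regiodefined enolate 8; transmetalation gives the less basic tin enolate 9, which the allylic iodide 6 C-alkylates at the α-carbon (future C4a) in an SN2 reaction. The closest known reaction type is the three-component coupling of 4-silyloxycyclopent-2-enones used for prostaglandins (organocopper conjugate addition, tin enolate, allylic iodide in HMPA). No ring is closed; the two skeletal bonds C7a–C1 and C4a–C4 are formed. The vinyl group should enter anti to the silyloxy group on the neighbouring quaternary carbon and the methallyl group anti to the vinyl group, both by substrate control, and both centres are erased later. The step needs 1,4- over 1,2-addition, which copper secures, and alkylation at C4a before proton transfer moves the enolate to C6, where loss of the C7 silyloxy group would follow; this is secured by the specific enolate from the conjugate addition, the low basicity of the tin enolate, the reactive allylic iodide and the low temperature.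

Step 5
Reactants: 11 (4S)-4-benzyl-1,3-oxazolidin-2-one; 12 octanoyl chloride
Product: 13 (4S)-4-benzyl-3-octanoyl-1,3-oxazolidin-2-one
Conditions: n-BuLi, THF, −78 °C; then 12, −78 → 0 °C
Reagents that add atoms: none
Why: N-acylation of the lithiated Evans oxazolidinone by the acid chloride.

Step 6
Reactants: 13 (4S)-4-benzyl-3-octanoyl-1,3-oxazolidin-2-one
Product: 14 (4S)-4-benzyl-3-[(2S)-2-methyloctanoyl]-1,3-oxazolidin-2-one
Conditions: NaN(SiMe3)2, THF, −78 °C; MeI
Reagents that add atoms: iodomethane, CI
Why: Evans asymmetric alkylation, in which the chelated sodium Z-enolate is methylated on the face opposite the benzyl group, setting the (S) centre of the side chain.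

Step 7
Reactants: 14 (4S)-4-benzyl-3-[(2S)-2-methyloctanoyl]-1,3-oxazolidin-2-one
Product: 15 (2S)-2-methyloctan-1-ol
Conditions: LiBH4, MeOH (1 equiv), Et2O, 0 °C
Reagents that add atoms: none
Why: Reductive cleavage of the imide by borohydride gives the primary alcohol without enolising the α-centre and returns the auxiliary.

Step 8
Reactants: 15 (2S)-2-methyloctan-1-ol
Product: 16 (2S)-2-methyloctanal
Conditions: TEMPO (cat.), PhI(OAc)2, CH2Cl2, rt
Reagents that add atoms: none
Why: Oxoammonium-mediated (TEMPO) oxidation is non-basic and stops at the aldehyde, so the α-centre should not epimerise; the aldehyde is used at once.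

Step 9
Reactants: 16 (2S)-2-methyloctanal; 7 vinylmagnesium bromide
Product: 17 (4S)-4-methyldec-1-en-3-ol (C3 epimers)
Conditions: THF, −78 °C; aq. NH4Cl
Reagents that add atoms: none
Why: Grignard 1,2-addition at low temperature outruns enolisation of the α-branched aldehyde; the new carbinol centre forms as a mixture (Felkin isomer expected to predominate), which is irrelevant because this carbon ends as the ketone.

Step 10
Reactants: 17 (4S)-4-methyldec-1-en-3-ol
Product: 18 1-methoxy-4-({[(4S)-4-methyldec-1-en-3-yl]oxy}methyl)benzene (C3 epimers)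
Conditions: NaH, 4-methoxybenzyl chloride, n-Bu4NI (cat.), DMF, 0 °C → rt
Reagents that add atoms: 4-methoxybenzyl chloride, COc1ccc(CCl)cc1
Why: Williamson etherification gives a base-stable ether that can later be removed oxidatively without touching the tertiary silyl ether.

Step 11
Reactants: 18 1-methoxy-4-({[(4S)-4-methyldec-1-en-3-yl]oxy}methyl)benzene
Product: 19 (3S)-2-[(4-methoxyphenyl)methoxy]-3-methylnonanal (C2 epimers)
Conditions: O3, pyridine, CH2Cl2, −78 °C
Reagents that add atoms: ozone, [O-][O+]=O
Why: Pyridine-mediated ozonolysis of the terminal alkene gives the α-alkoxy aldehyde directly without a peroxide work-up, the anisyl ring reacting far more slowly than the monosubstituted alkene.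

Step 12
Reactants: 10 (2R,3R,4R)-3-ethenyl-4-methyl-2-(2-methylprop-2-en-1-yl)-4-[(triethylsilyl)oxy]cyclopentan-1-one; 19 (3S)-2-[(4-methoxyphenyl)methoxy]-3-methylnonanal
Product: 22 (2R,3R,4S,5E)-3-ethenyl-5-{(3S)-2-[(4-methoxyphenyl)methoxy]-3-methylnonylidene}-4-methyl-2-(2-methylprop-2-en-1-yl)-4-[(triethylsilyl)oxy]cyclopentan-1-one, via lithium aldolate 20 (not isolated), via aldol mesylate 21 (not isolated)
Conditions: LiN(i-Pr)2, THF, −78 °C; 19; MsCl, −78 → 0 °C; DBU, 0 °C → rt
Reagents that add atoms: none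
Why: Kinetic deprotonation at the C6 methylene (the less substituted α-carbon) and aldol addition to the reactive α-alkoxy aldehyde, then mesylation of the aldolate and E1cB elimination, amount to a directed aldol condensation; the transient C6 and C1′ centres vanish, the chain is expected on the C7 side, and any other geometry or C2′ epimer converges later.

Step 13
Reactants: 22 (2R,3R,4S,5E)-3-ethenyl-5-{(3S)-2-[(4-methoxyphenyl)methoxy]-3-methylnonylidene}-4-methyl-2-(2-methylprop-2-en-1-yl)-4-[(triethylsilyl)oxy]cyclopentan-1-one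
Product: 23 (3R,4S,5E)-3-ethenyl-5-{(3S)-2-[(4-methoxyphenyl)methoxy]-3-methylnonylidene}-4-methyl-2-(2-methylprop-2-en-1-yl)-4-[(triethylsilyl)oxy]cyclopent-1-en-1-yl trifluoromethanesulfonate
Conditions: KN(SiMe3)2, THF, −78 °C; Comins' reagent
Reagents that add atoms: N-(5-chloropyridin-2-yl)-1,1,1-trifluoro-N-[(trifluoromethyl)sulfonyl]methanesulfonamide (Comins' reagent), FC(F)(F)S(=O)(=O)N(c1ccc(Cl)cn1)S(=O)(=O)C(F)(F)F
Why: Enol triflate formation: the only α-hydrogen left (C4a–H) is removed kinetically and the cross-conjugated dienolate is O-sulfonylated, which makes C4a and C5 trigonal and erases the C4a centre.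

Step 14
Reactants: 23 (3R,4S,5E)-3-ethenyl-5-{(3S)-2-[(4-methoxyphenyl)methoxy]-3-methylnonylidene}-4-methyl-2-(2-methylprop-2-en-1-yl)-4-[(triethylsilyl)oxy]cyclopent-1-en-1-yl trifluoromethanesulfonate
Product: 24 methyl (3R,4S,5Z)-3-ethenyl-5-{(3S)-2-[(4-methoxyphenyl)methoxy]-3-methylnonylidene}-4-methyl-2-(2-methylprop-2-en-1-yl)-4-[(triethylsilyl)oxy]cyclopent-1-ene-1-carboxylate
Conditions: CO (1 atm), Pd(OAc)2 (5 mol %), PPh3, Et3N, MeOH, DMF, 50 °C
Reagents that add atoms: carbon monoxide, [C-]#[O+]; methanol, CO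
Why: Palladium-catalysed alkoxycarbonylation of an enol triflate (oxidative addition to zerovalent palladium formed in situ, CO insertion, methanolysis), CO insertion being faster than a strained 4-exo or 5-endo Heck closure onto the pendant alkenes.

Step 15
Reactants: 24 methyl (3R,4S,5Z)-3-ethenyl-5-{(3S)-2-[(4-methoxyphenyl)methoxy]-3-methylnonylidene}-4-methyl-2-(2-methylprop-2-en-1-yl)-4-[(triethylsilyl)oxy]cyclopent-1-ene-1-carboxylate
Product: 25 methyl (3R,4S,5Z)-3-ethenyl-5-[(3S)-2-hydroxy-3-methylnonylidene]-4-methyl-2-(2-methylprop-2-en-1-yl)-4-[(triethylsilyl)oxy]cyclopent-1-ene-1-carboxylate (C2′ epimers)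
Conditions: DDQ, CH2Cl2/pH 7 buffer, 0 °C
Reagents that add atoms: none
Why: Oxidative cleavage of the 4-methoxybenzyl ether by DDQ through the benzylic oxocarbenium ion and its hydrolysis, to which the silyl ether, the ester and the isolated alkenes are inert.

Step 16
Reactants: 25 methyl (3R,4S,5Z)-3-ethenyl-5-[(3S)-2-hydroxy-3-methylnonylidene]-4-methyl-2-(2-methylprop-2-en-1-yl)-4-[(triethylsilyl)oxy]cyclopent-1-ene-1-carboxylate
Product: 26 methyl (3R,4S,5Z)-3-ethenyl-4-methyl-5-[(3S)-3-methyl-2-oxononylidene]-2-(2-methylprop-2-en-1-yl)-4-[(triethylsilyl)oxy]cyclopent-1-ene-1-carboxylate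
Conditions: Dess–Martin periodinane, CH2Cl2, 0 °C → rt
Reagents that add atoms: none
Why: Dess–Martin oxidation of the secondary allylic alcohol is non-basic, so the adjacent (S) centre should not enolise; placing the ketone now makes both conjugated alkenes electron-poor before ozonolysis and leaves no ionisable allylic carbinol once the electron-rich pyran exists.

Step 17
Reactants: 26 methyl (3R,4S,5Z)-3-ethenyl-4-methyl-5-[(3S)-3-methyl-2-oxononylidene]-2-(2-methylprop-2-en-1-yl)-4-[(triethylsilyl)oxy]cyclopent-1-ene-1-carboxylate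
Product: 28 methyl (6Z,7R)-3,7-dimethyl-6-[(3S)-3-methyl-2-oxononylidene]-7-[(triethylsilyl)oxy]-6,7-dihydrocyclopenta[c]pyran-5-carboxylate, via keto aldehyde 27 (not isolated)
Conditions: O3, pyridine, CH2Cl2, −78 °C; then TsOH·H2O, −78 °C → rt
Reagents that add atoms: ozone, [O-][O+]=O
Why: Ozone should cleave the two isolated terminal alkenes much faster than the ester- and ketone-conjugated C4a=C5 and C6=C1′ bonds, and the 1,5-keto aldehyde 27, whose C7a–H and C4–H are vinylogously acidic, should enolise and cyclodehydrate under the pyridinium tosylate formed in the flask (six-membered hemiketal, then loss of water) to the conjugated 4-alkylidene-4H-pyran, erasing the C7a centre.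

Step 18
Reactants: 28 methyl (6Z,7R)-3,7-dimethyl-6-[(3S)-3-methyl-2-oxononylidene]-7-[(triethylsilyl)oxy]-6,7-dihydrocyclopenta[c]pyran-5-carboxylate
Product: 29 methyl (6Z,7R)-7-hydroxy-3,7-dimethyl-6-[(3S)-3-methyl-2-oxononylidene]-6,7-dihydrocyclopenta[c]pyran-5-carboxylate
Conditions: HF·pyridine, pyridine, THF, 0 °C → rt
Reagents that add atoms: none
Why: Fluoride-mediated cleavage of the tertiary triethylsilyl ether under buffered, non-basic conditions should leave the ketone α-centre and C7 untouched, while the push–pull C6 alkylidene (partial single-bond character through its pyrylium enolate form) can settle in the hydrogen-bonded Z geometry of the target.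

Compound list
1 | (R)-(−)-linalool, (3R)-3,7-dimethylocta-1,6-dien-3-ol | C=C[C@](C)(O)CCC=C(C)C | starting material
2 | (1R)-1-methylcyclopent-2-en-1-ol | C1=C[C@](C)(O)CC1 | intermediate
3 | triethyl{[(1R)-1-methylcyclopent-2-en-1-yl]oxy}silane | C1=C[C@](C)(O[Si](CC)(CC)CC)CC1 | intermediate
4 | (4R)-4-methyl-4-[(triethylsilyl)oxy]cyclopent-2-en-1-one | O=C1C=C[C@](C)(O[Si](CC)(CC)CC)C1 | intermediate
5 | 3-chloro-2-methylprop-1-ene | C=C(C)CCl | starting material
6 | 3-iodo-2-methylprop-1-ene | C=C(C)CI | intermediate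
7 | vinylmagnesium bromide | C=C[Mg]Br | starting material
8 | bromomagnesium (3R,4R)-3-ethenyl-4-methyl-4-[(triethylsilyl)oxy]cyclopent-1-en-1-olate | Br[Mg]OC1=C[C@@H](C=C)[C@](C)(O[Si](CC)(CC)CC)C1 | intermediate
9 | {[(3R,4R)-3-ethenyl-4-methyl-4-[(triethylsilyl)oxy]cyclopent-1-en-1-yl]oxy}triphenylstannane | c1ccccc1[Sn](c1ccccc1)(c1ccccc1)OC1=C[C@@H](C=C)[C@](C)(O[Si](CC)(CC)CC)C1 | intermediate
10 | (2R,3R,4R)-3-ethenyl-4-methyl-2-(2-methylprop-2-en-1-yl)-4-[(triethylsilyl)oxy]cyclopentan-1-one (2,3-trans, vinyl anti to the silyloxy group) | O=C1C[C@@](C)(O[Si](CC)(CC)CC)[C@H](C=C)[C@H]1CC(C)=C | intermediate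
11 | (4S)-4-benzyl-1,3-oxazolidin-2-one | O=C1N[C@@H](Cc2ccccc2)CO1 | starting material
12 | octanoyl chloride | CCCCCCCC(=O)Cl | starting material
13 | (4S)-4-benzyl-3-octanoyl-1,3-oxazolidin-2-one | CCCCCCCC(=O)N1[C@@H](Cc2ccccc2)COC1=O | intermediate
14 | (4S)-4-benzyl-3-[(2S)-2-methyloctanoyl]-1,3-oxazolidin-2-one | CCCCCC[C@H](C)C(=O)N1[C@@H](Cc2ccccc2)COC1=O | intermediate
15 | (2S)-2-methyloctan-1-ol | CCCCCC[C@H](C)CO | intermediate
16 | (2S)-2-methyloctanal | CCCCCC[C@H](C)C=O | intermediate
17 | (4S)-4-methyldec-1-en-3-ol (C3 epimers) | CCCCCC[C@H](C)C(O)C=C | intermediate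
18 | 1-methoxy-4-({[(4S)-4-methyldec-1-en-3-yl]oxy}methyl)benzene (C3 epimers) | CCCCCC[C@H](C)C(OCc1ccc(OC)cc1)C=C | intermediate
19 | (3S)-2-[(4-methoxyphenyl)methoxy]-3-methylnonanal (C2 epimers) | CCCCCC[C@H](C)C(OCc1ccc(OC)cc1)C=O | intermediate
20 | lithium aldolate from C6 of 10 and the formyl carbon of 19 (C6, C1′, C2′ mixtures; other centres as in 10) | O=C1[C@H](CC(C)=C)[C@@H](C=C)[C@](C)(O[Si](CC)(CC)CC)C1C(O[Li])C(OCc1ccc(OC)cc1)[C@@H](C)CCCCCC | intermediate
21 | C1′ methanesulfonate of the aldol (C6, C1′, C2′ mixtures) | O=C1[C@H](CC(C)=C)[C@@H](C=C)[C@](C)(O[Si](CC)(CC)CC)C1C(OS(C)(=O)=O)C(OCc1ccc(OC)cc1)[C@@H](C)CCCCCC | intermediate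
22 | (2R,3R,4S,5E)-3-ethenyl-5-{(3S)-2-[(4-methoxyphenyl)methoxy]-3-methylnonylidene}-4-methyl-2-(2-methylprop-2-en-1-yl)-4-[(triethylsilyl)oxy]cyclopentan-1-one (C2′ epimers) | O=C1[C@H](CC(C)=C)[C@@H](C=C)[C@](C)(O[Si](CC)(CC)CC)/C1=C\C(OCc1ccc(OC)cc1)[C@@H](C)CCCCCC | intermediate
23 | (3R,4S,5E)-3-ethenyl-5-{(3S)-2-[(4-methoxyphenyl)methoxy]-3-methylnonylidene}-4-methyl-2-(2-methylprop-2-en-1-yl)-4-[(triethylsilyl)oxy]cyclopent-1-en-1-yl trifluoromethanesulfonate (C2′ epimers) | O=S(=O)(OC1=C(CC(C)=C)[C@@H](C=C)[C@](C)(O[Si](CC)(CC)CC)/C1=C\C(OCc1ccc(OC)cc1)[C@@H](C)CCCCCC)C(F)(F)F | intermediate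
24 | methyl (3R,4S,5Z)-3-ethenyl-5-{(3S)-2-[(4-methoxyphenyl)methoxy]-3-methylnonylidene}-4-methyl-2-(2-methylprop-2-en-1-yl)-4-[(triethylsilyl)oxy]cyclopent-1-ene-1-carboxylate (C2′ epimers) | COC(=O)C1=C(CC(C)=C)[C@@H](C=C)[C@](C)(O[Si](CC)(CC)CC)/C1=C\C(OCc1ccc(OC)cc1)[C@@H](C)CCCCCC | intermediate
25 | methyl (3R,4S,5Z)-3-ethenyl-5-[(3S)-2-hydroxy-3-methylnonylidene]-4-methyl-2-(2-methylprop-2-en-1-yl)-4-[(triethylsilyl)oxy]cyclopent-1-ene-1-carboxylate (C2′ epimers) | COC(=O)C1=C(CC(C)=C)[C@@H](C=C)[C@](C)(O[Si](CC)(CC)CC)/C1=C\C(O)[C@@H](C)CCCCCC | intermediate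
26 | methyl (3R,4S,5Z)-3-ethenyl-4-methyl-5-[(3S)-3-methyl-2-oxononylidene]-2-(2-methylprop-2-en-1-yl)-4-[(triethylsilyl)oxy]cyclopent-1-ene-1-carboxylate | COC(=O)C1=C(CC(C)=C)[C@@H](C=C)[C@](C)(O[Si](CC)(CC)CC)/C1=C\C(=O)[C@@H](C)CCCCCC | intermediate
27 | methyl (3R,4S,5Z)-3-formyl-4-methyl-5-[(3S)-3-methyl-2-oxononylidene]-2-(2-oxopropyl)-4-[(triethylsilyl)oxy]cyclopent-1-ene-1-carboxylate | COC(=O)C1=C(CC(C)=O)[C@@H](C=O)[C@](C)(O[Si](CC)(CC)CC)/C1=C\C(=O)[C@@H](C)CCCCCC | intermediate
28 | methyl (6Z,7R)-3,7-dimethyl-6-[(3S)-3-methyl-2-oxononylidene]-7-[(triethylsilyl)oxy]-6,7-dihydrocyclopenta[c]pyran-5-carboxylate | CCCCCC[C@H](C)C(=O)/C=C1/C(C(=O)OC)=C2C=C(C)OC=C2[C@]1(C)O[Si](CC)(CC)CC | intermediate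
29 | methyl (6Z,7R)-7-hydroxy-3,7-dimethyl-6-[(3S)-3-methyl-2-oxononylidene]-6,7-dihydrocyclopenta[c]pyran-5-carboxylate | CCCCCC[C@H](C)C(=O)/C=C1/C(C(=O)OC)=C2C=C(C)OC=C2[C@]1(C)O | target

Total steps: 18. Longest linear sequence: 14 steps (steps 5 to 11, then 12 to 18); the ring A line from linalool runs over 10 steps (1, 2, 4, 12 to 18).

Steps most likely to fail

Step 4. Proton transfer between the enolate and the ketone already alkylated would move the enolate to C6, where the C7 silyloxy group is lost or a second alkylation occurs; the conjugate addition beside the quaternary carbon may also be slow enough for 1,2-addition to compete. The fallback sets out from 4 and comes back at 10; it makes the two bonds in separate operations and avoids enolate alkylation altogether. α-Iodination of 4 (I2, pyridine, CH2Cl2) should give (4R)-2-iodo-4-methyl-4-[(triethylsilyl)oxy]cyclopent-2-en-1-one F1. Stille coupling with commercial tributyl(2-methylprop-2-en-1-yl)stannane (Pd2(dba)3 as zerovalent palladium source, AsPh3, CuI, N-methylpyrrolidone) should give (4R)-4-methyl-2-(2-methylprop-2-en-1-yl)-4-[(triethylsilyl)oxy]cyclopent-2-en-1-one F2. Copper-catalysed conjugate addition of 7 (CuBr·SMe2, THF, −78 °C) then gives the bromomagnesium enolate of the adduct F3, which is protonated cold with aqueous NH4Cl to 10; any C4a epimer converges at 23.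

Step 12. The C6 lithium enolate may expel the C7 silyloxy group by β-elimination, the hindered enolate may enolise the aldehyde instead of adding to it, or the aldolate may revert during mesylation. The fallback sets out from 10 and comes back at 22; it replaces the free enolate by a neutral enol silane. Deprotonation with LiN(i-Pr)2 in the presence of Me3SiCl (in situ quench, THF, −78 °C) should give the kinetic C5–C6 trimethylsilyl enol ether of 10 F4. Mukaiyama aldol addition to 19 (BF3·OEt2, CH2Cl2, −78 °C) should give the neutral β-hydroxy ketone F5. Mesylation (MsCl, Et3N) to 21 and elimination with DBU then give 22.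

Step 17. Ozone may attack the conjugated C6=C1′ or C4a=C5 bonds, or the β-silyloxy aldehyde may lose the C7 silyloxy group under the basic additive before the ring closes. The fallback sets out from 26 and comes back at 28; it separates alkene oxidation from carbonyl release. Dihydroxylation of the two terminal alkenes (catalytic OsO4, octavalent osmium, N-methylmorpholine N-oxide, acetone/water) should stop at the purifiable tetraol F6, the electron-poor conjugated alkenes reacting far more slowly. Glycol cleavage with Pb(OAc)4 (tetravalent lead) in CH2Cl2 under neutral, anhydrous conditions releases keto aldehyde 27, which is closed directly with pyridinium tosylate to 28.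

Further compounds
F1 | step 4 | (4R)-2-iodo-4-methyl-4-[(triethylsilyl)oxy]cyclopent-2-en-1-one | O=C1C(I)=C[C@](C)(O[Si](CC)(CC)CC)C1
F2 | step 4 | (4R)-4-methyl-2-(2-methylprop-2-en-1-yl)-4-[(triethylsilyl)oxy]cyclopent-2-en-1-one | O=C1C(CC(C)=C)=C[C@](C)(O[Si](CC)(CC)CC)C1
F3 | step 4 | bromomagnesium (3R,4R)-3-ethenyl-4-methyl-2-(2-methylprop-2-en-1-yl)-4-[(triethylsilyl)oxy]cyclopent-1-en-1-olate | Br[Mg]OC1=C(CC(C)=C)[C@@H](C=C)[C@](C)(O[Si](CC)(CC)CC)C1
F4 | step 12 | kinetic C5–C6 trimethylsilyl enol ether of 10 (ring centres as in 10) | C[Si](C)(C)OC1=C[C@@](C)(O[Si](CC)(CC)CC)[C@H](C=C)[C@H]1CC(C)=C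
F5 | step 12 | β-hydroxy ketone from C6 of 10 and the formyl carbon of 19 (C6, C1′, C2′ mixtures) | O=C1[C@H](CC(C)=C)[C@@H](C=C)[C@](C)(O[Si](CC)(CC)CC)C1C(O)C(OCc1ccc(OC)cc1)[C@@H](C)CCCCCC
F6 | step 17 | tetraol of 26, with the vinyl and the methallyl alkene each dihydroxylated (carbinol mixtures) | COC(=O)C1=C(CC(C)(O)CO)[C@@H](C(O)CO)[C@](C)(O[Si](CC)(CC)CC)/C1=C\C(=O)[C@@H](C)CCCCCC
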